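## Retrosynthetic overview

1. The allylic acetate C–O bond is the key disconnection. It is made late by an imine-directed palladium C–H acetoxylation of the ring methyl group that lies cis to the formyl group of a 2-methylcyclopent-1-ene-1-carbaldehyde. The side-chain aldehyde is unmasked last from a primary silyl ether.
2. The cyclopentene is the only ring formed. It comes from glycol cleavage of a cyclohexane-1,2-diol followed by intramolecular aldol condensation (ring contraction, step 4).
3. The side-chain stereocenter and its oxygen come from a catalyst-controlled anti-Markovnikov hydroboration–oxidation of a 1,1-disubstituted alkene.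
4. The C20 skeleton comes from allylic metalation of a commercial limonene-derived diol and alkylation with geranyl bromide. The ring stereocenter is taken from the diol.

Assumption: the hand of DTBM-SEGPHOS that gives the 2′R alcohol in step 2 is fixed in a pilot run (the step is catalyst-controlled); 1 is bought as (+)-limonene-1,2-diol, also one step from (+)-limonene oxide.

C2′ below means the side-chain carbon that carries the formyl group in the target.

## Route

**Step 1**
Reactants: 1 (1S,2S,4R)-1-methyl-4-(prop-1-en-2-yl)cyclohexane-1,2-diol; 2 geranyl bromide, (2E)-1-bromo-3,7-dimethylocta-2,6-diene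
Product: 4 (1S,2S,4R)-4-[(5E)-6,10-dimethylundeca-1,5,9-trien-2-yl]-1-methylcyclohexane-1,2-diol, via trilithio diolate 3 (not isolated)
Conditions: n-BuLi (3.3 equiv), TMEDA (3.3 equiv), Et2O–hexane, 0 °C to rt, 20 h; then 2 (1.1 equiv), THF, −78 to 0 °C; H2O
Reagents that add atoms: none
Why: Two equivalents of base make the dialkoxide and the third, activated by TMEDA, removes the kinetically most acidic proton (the allylic methyl of the 1,1-disubstituted alkene, as in limonene and isopulegol metalations) to give a 2-substituted allyllithium with two equivalent termini, which is alkylated at carbon by the primary allylic bromide (allylic metalation–SN2 alkylation); no stereocenter is touched and the E-alkene of 2 is kept.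

**Step 2**
Reactants: 4 (1S,2S,4R)-4-[(5E)-6,10-dimethylundeca-1,5,9-trien-2-yl]-1-methylcyclohexane-1,2-diol
Product: 6 (1S,2S,4R)-4-[(2R,5E)-1-hydroxy-6,10-dimethylundeca-5,9-dien-2-yl]-1-methylcyclohexane-1,2-diol, via tris(pinacolboryl) intermediate 5 (not isolated)
Conditions: CuCl (5 mol %), DTBM-SEGPHOS (6 mol %) as the enantiomer that leads to the 2′R alcohol, KOtBu (10 mol %), HBpin (4 equiv), THF, rt, 24 h; then NaBO3·4H2O, THF–H2O, rt
Reagents that add atoms: sodium perborate [Na+].[O-]OB=O (oxygen of the new hydroxyl); pinacolborane CC1(C)OBOC1(C)C (boron in 5, hydrogen at C2′ in 6)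
Why: Copper hydride-catalysed enantioselective anti-Markovnikov hydroboration: the ligated monovalent copper hydride adds only to the unhindered 1,1-disubstituted alkene (copper to CH2, hydride to C2′) and the chiral bisphosphine selects the alkene face, which sets C2′ as R under catalyst control; perborate then replaces boron by oxygen without touching C2′ and frees the two hydroxyls that were O-borylated in the flask.

**Step 3**
Reactants: 6 (1S,2S,4R)-4-[(2R,5E)-1-hydroxy-6,10-dimethylundeca-5,9-dien-2-yl]-1-methylcyclohexane-1,2-diol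
Product: 7 (1S,2S,4R)-4-[(2R,5E)-6,10-dimethyl-1-(triethylsilyloxy)undeca-5,9-dien-2-yl]-1-methylcyclohexane-1,2-diol
Conditions: Et3SiCl (1.05 equiv), imidazole, CH2Cl2, −40 °C
Reagents that add atoms: chlorotriethylsilane CC[Si](Cl)(CC)CC
Why: Kinetic silylation: the primary alcohol reacts far faster than the tertiary alcohol or the secondary alcohol next to a quaternary carbon, so one equivalent at low temperature gives the mono-silyl ether.

**Step 4**
Reactants: 7 (1S,2S,4R)-4-[(2R,5E)-6,10-dimethyl-1-(triethylsilyloxy)undeca-5,9-dien-2-yl]-1-methylcyclohexane-1,2-diol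
Product: 9 (5S)-5-[(2R,5E)-6,10-dimethyl-1-(triethylsilyloxy)undeca-5,9-dien-2-yl]-2-methylcyclopent-1-ene-1-carbaldehyde, via keto aldehyde 8 (not isolated)
Conditions: NaIO4 on silica gel, CH2Cl2, rt; filter; then piperidine (0.3 equiv), AcOH (0.3 equiv), toluene, 60 °C
Reagents that add atoms: none
Why: Periodate glycol cleavage opens the cyclohexane between the two carbinol carbons without touching the alkenes, and piperidinium acetate then closes the cyclopentene by intramolecular aldol condensation of the aldehyde enamine onto the methyl ketone (the ring contraction known for the limonene series); neither stereocenter is alpha to a carbonyl, so both are kept.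

**Step 5**
Reactants: 9 (5S)-5-[(2R,5E)-6,10-dimethyl-1-(triethylsilyloxy)undeca-5,9-dien-2-yl]-2-methylcyclopent-1-ene-1-carbaldehyde
Product: 10 {(3S)-3-[(2R,5E)-6,10-dimethyl-1-(triethylsilyloxy)undeca-5,9-dien-2-yl]-2-formylcyclopent-1-en-1-yl}methyl acetate
Conditions: Pd(OAc)2 (10 mol %), 2-aminoisobutyric acid (30 mol %), 2,6-dimethyl-1,4-benzoquinone (1.5 equiv), AcOH (5 equiv), 1,4-dioxane, 45 °C
Reagents that add atoms: acetic acid CC(=O)O
Why: Proposed new method: reversible condensation of the enal with the amino acid gives an imino-carboxylate that chelates divalent palladium and holds it next to the only C–H bonds it can reach, those of the methyl group cis to the formyl group, so concerted metalation–deprotonation gives a six-membered allyl palladacycle; quinone-assisted C–O reductive elimination with acetate at the primary terminus and imine hydrolysis release 10, and the quinone re-oxidises zerovalent palladium. The closest known reaction types are the transient-directing-group benzylic C–H acyloxylation of 2-methylbenzaldehydes with Pd(OAc)2 and the Pd(OAc)2/benzoquinone allylic C–H acetoxylation; the cyclic cis-beta-methyl enal is an untested substrate class, the ring CH2 trans to the formyl group and the tertiary C–H are out of reach, and no stereocenter is formed.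

**Step 6**
Reactants: 10 {(3S)-3-[(2R,5E)-6,10-dimethyl-1-(triethylsilyloxy)undeca-5,9-dien-2-yl]-2-formylcyclopent-1-en-1-yl}methyl acetate
Product: 12 {(3S)-3-[(2R,5E)-6,10-dimethyl-1-oxoundeca-5,9-dien-2-yl]-2-formylcyclopent-1-en-1-yl}methyl acetate, via alkoxysulfonium chloride 11 (not isolated)
Conditions: (COCl)2 (4 equiv), DMSO (8 equiv), CH2Cl2, −78 to −40 °C; then i-Pr2NEt, −78 to −20 °C; pH 7 buffer
Reagents that add atoms: none
Why: Swern oxidation applied directly to a primary triethylsilyl ether: activated DMSO cleaves the primary O–Si bond and forms the alkoxysulfonium salt, which the hindered base turns into the aldehyde at low temperature, so the C2′ stereocenter, the acetate and the enal are left as they are.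

## Compound list

1 | (1S,2S,4R)-1-methyl-4-(prop-1-en-2-yl)cyclohexane-1,2-diol [(+)-limonene-1,2-diol] | C[C@]1(O)CC[C@H](C[C@@H]1O)C(C)=C | starting material
2 | geranyl bromide, (2E)-1-bromo-3,7-dimethylocta-2,6-diene | CC(C)=CCC/C(C)=C/CBr | starting material
3 | dilithium (1S,2S,4R)-4-(3-lithioprop-1-en-2-yl)-1-methylcyclohexane-1,2-diolate | C[C@]1(O[Li])CC[C@H](C[C@@H]1O[Li])C(=C)C[Li] | intermediate
4 | (1S,2S,4R)-4-[(5E)-6,10-dimethylundeca-1,5,9-trien-2-yl]-1-methylcyclohexane-1,2-diol | C[C@]1(O)CC[C@H](C[C@@H]1O)C(=C)CC/C=C(\C)CCC=C(C)C | intermediate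
5 | (1S,2S,4R)-4-[(2R,5E)-6,10-dimethyl-1-(4,4,5,5-tetramethyl-1,3,2-dioxaborolan-2-yl)undeca-5,9-dien-2-yl]-1-methylcyclohexane-1,2-diol, both hydroxyls as O-(4,4,5,5-tetramethyl-1,3,2-dioxaborolan-2-yl) borates | C[C@]1(OB2OC(C)(C)C(C)(C)O2)CC[C@H](C[C@@H]1OB1OC(C)(C)C(C)(C)O1)[C@H](CB1OC(C)(C)C(C)(C)O1)CC/C=C(\C)CCC=C(C)C | intermediate
6 | (1S,2S,4R)-4-[(2R,5E)-1-hydroxy-6,10-dimethylundeca-5,9-dien-2-yl]-1-methylcyclohexane-1,2-diol | C[C@]1(O)CC[C@H](C[C@@H]1O)[C@H](CO)CC/C=C(\C)CCC=C(C)C | intermediate
7 | (1S,2S,4R)-4-[(2R,5E)-6,10-dimethyl-1-(triethylsilyloxy)undeca-5,9-dien-2-yl]-1-methylcyclohexane-1,2-diol | C[C@]1(O)CC[C@H](C[C@@H]1O)[C@H](CO[Si](CC)(CC)CC)CC/C=C(\C)CCC=C(C)C | intermediate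
8 | (3R)-3-[(2R,5E)-6,10-dimethyl-1-(triethylsilyloxy)undeca-5,9-dien-2-yl]-6-oxoheptanal | CC(=O)CC[C@H](CC=O)[C@H](CO[Si](CC)(CC)CC)CC/C=C(\C)CCC=C(C)C | intermediate
9 | (5S)-5-[(2R,5E)-6,10-dimethyl-1-(triethylsilyloxy)undeca-5,9-dien-2-yl]-2-methylcyclopent-1-ene-1-carbaldehyde | CC1=C(C=O)[C@H]([C@H](CO[Si](CC)(CC)CC)CC/C=C(\C)CCC=C(C)C)CC1 | intermediate
10 | {(3S)-3-[(2R,5E)-6,10-dimethyl-1-(triethylsilyloxy)undeca-5,9-dien-2-yl]-2-formylcyclopent-1-en-1-yl}methyl acetate | CC(=O)OCC1=C(C=O)[C@H]([C@H](CO[Si](CC)(CC)CC)CC/C=C(\C)CCC=C(C)C)CC1 | intermediate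
11 | ({(2R,5E)-2-[(1S)-3-(acetoxymethyl)-2-formylcyclopent-2-en-1-yl]-6,10-dimethylundeca-5,9-dien-1-yl}oxy)dimethylsulfonium chloride | CC(=O)OCC1=C(C=O)[C@H]([C@H](CO[S+](C)C)CC/C=C(\C)CCC=C(C)C)CC1.[Cl-] | intermediate
12 | {(3S)-3-[(2R,5E)-6,10-dimethyl-1-oxoundeca-5,9-dien-2-yl]-2-formylcyclopent-1-en-1-yl}methyl acetate (CNP0280859.2) | CC(=O)OCC1=C(C=O)[C@H]([C@H](C=O)CC/C=C(\C)CCC=C(C)C)CC1 | target

## Step count and weak points

Total steps: 6. Longest linear sequence: 6 (from 1).

**Step 5 (the new C–H acetoxylation).** The risks are slow imine formation with the hindered enal, amine–quinone adducts, and loss of the silyl ether in acetic acid. The fallback sets out from 9 and uses known chemistry. Kinetic deprotonation of the methyl group cis to the formyl group with KN(SiMe3)2 at −78 °C and O-silylation with Et3SiCl gives the (Z)-silyl dienol ether F4. One equivalent of dimethyldioxirane at −78 °C oxidises the electron-rich diene terminus (vinylogous Rubottom oxidation, as in the gamma-hydroxylation of steroid dienol ethers), faster than the trisubstituted alkenes, and after loss of silicon gives the gamma-hydroxy enal F5. Ac2O, pyridine and DMAP then give 10, where the route is rejoined.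

**Step 1 (metalation of the free diol).** The dialkoxide may be poorly soluble or metalate sluggishly. The fallback sets out from 1. Both hydroxyls are silylated with Et3SiOTf and 2,6-lutidine to give the bis(triethylsilyl) ether F1, which behaves as a plain limonene-type substrate toward n-BuLi/TMEDA. Alkylation with 2 gives the geranylated bis(silyl) ether F2, and Bu4NF in THF returns 4.

**Step 2 (diastereocontrol at C2′).** The alkene carries a secondary and a primary alkyl group, so catalyst discrimination may be modest, and the free hydroxyls consume hydride. The fallback sets out from 4 and gives up catalyst control. Hydroboration with 9-BBN (3.5 equiv, two consumed by the hydroxyls) and NaOH/H2O2 is selective for the 1,1-disubstituted alkene and gives 6 together with its C2′-epimeric triol F3 in about equal amounts. The two are separated by chromatography and 6 re-enters at step 3.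

## Further compounds

F1 | step 1 | (1S,2S,4R)-1-methyl-4-(prop-1-en-2-yl)-1,2-bis(triethylsilyloxy)cyclohexane | C[C@]1(O[Si](CC)(CC)CC)CC[C@H](C[C@@H]1O[Si](CC)(CC)CC)C(C)=C
F2 | step 1 | (1S,2S,4R)-4-[(5E)-6,10-dimethylundeca-1,5,9-trien-2-yl]-1-methyl-1,2-bis(triethylsilyloxy)cyclohexane | C[C@]1(O[Si](CC)(CC)CC)CC[C@H](C[C@@H]1O[Si](CC)(CC)CC)C(=C)CC/C=C(\C)CCC=C(C)C
F3 | step 2 | (1S,2S,4R)-4-[(2S,5E)-1-hydroxy-6,10-dimethylundeca-5,9-dien-2-yl]-1-methylcyclohexane-1,2-diol | C[C@]1(O)CC[C@H](C[C@@H]1O)[C@@H](CO)CC/C=C(\C)CCC=C(C)C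
F4 | step 5 | triethyl({(Z)-[(5S)-5-[(2R,5E)-6,10-dimethyl-1-(triethylsilyloxy)undeca-5,9-dien-2-yl]-2-methylidenecyclopentylidene]methyl}oxy)silane | CC[Si](CC)(CC)O/C=C1\C(=C)CC[C@H]1[C@H](CO[Si](CC)(CC)CC)CC/C=C(\C)CCC=C(C)C
F5 | step 5 | (5S)-5-[(2R,5E)-6,10-dimethyl-1-(triethylsilyloxy)undeca-5,9-dien-2-yl]-2-(hydroxymethyl)cyclopent-1-ene-1-carbaldehyde | OCC1=C(C=O)[C@H]([C@H](CO[Si](CC)(CC)CC)CC/C=C(\C)CCC=C(C)C)CC1
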